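**Plan**

- Retrosynthesis: the cis pair C3–CH2OH / C4–CH2Ar of the oxolane is first tied through the CH2OH oxygen to the benzylic carbon (helper ring), giving a cis-fused 3,7-dioxabicyclo[3.3.0]octan-1-ol. The C2–C3 bond is then cut to a 5-aryl-4-[(arylmethoxy)methyl]oxolan-3-one, which is cut at O–CH2 and CO–CH2 (chloromethyl ketone), at the aldol bond and at the ether (oxa-Michael).
- Enabling feature: C2–H of the target ring is a benzylic ether C–H that stands, through O1 and C5, in a 1,6-relation to the oxygen on C3. A carbonyl group at C3 can therefore take this hydrogen and bond to C2, and its oxygen becomes the tertiary OH.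
- Forward order: chain assembly (oxa-Michael, N-acylation, syn-aldol, Weinreb amide, chloromethyl ketone), then the helper oxolan-3-one ring by O-alkylation, then the oxolane ring of the target by photochemical C–C closure. The helper ring is opened by ionic hydrogenation of its benzylic C–O bond, and debenzylation follows.
- Stereochemistry: the auxiliary aldol sets the aryl carbinol centre. Equilibration α to the ketone relays it to C4 (trans). The cis ring fusion in the key step then fixes C3, and the exo preference fixes C2. The relay centre ends as the CH2 of the benzyl group.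

Key step: step 8

Remark: 1, 2, 5 and 8 are taken as commercial. Both phenols travel as benzyl ethers, so the CH2–O ether made from 1 is a 3,4-dialkoxybenzyl ether (labile to strong acid and to DDQ); only mild acid is used before step 9.

**Route**

Step 1
Reactants: 1 4-(benzyloxy)-3-methoxybenzyl alcohol; 2 methyl acrylate
Product: 3 methyl 3-{[4-(benzyloxy)-3-methoxyphenyl]methoxy}propanoate
Conditions: 2 (3 equiv), t-BuOK (5 mol%), THF, 0 °C → rt
Reagents that add atoms: none
Why: Base-catalysed oxa-Michael addition of the benzylic alkoxide to the acrylate; no stereocentre is formed and excess acrylate limits transesterification.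

Step 2
Reactants: 3 methyl 3-{[4-(benzyloxy)-3-methoxyphenyl]methoxy}propanoate
Product: 4 3-{[4-(benzyloxy)-3-methoxyphenyl]methoxy}propanoic acid
Conditions: LiOH, THF/H2O, 0 °C → rt; then 1 M HCl to pH 3–4
Reagents that add atoms: lithium hydroxide, [Li+].[OH-]
Why: Ester saponification at 0 °C is faster than retro-oxa-Michael elimination, and the mild acidification leaves the dialkoxybenzyl ether intact.

Step 3
Reactants: 4 3-{[4-(benzyloxy)-3-methoxyphenyl]methoxy}propanoic acid; 5 (S)-4-benzyloxazolidin-2-one
Product: 7 (S)-4-benzyl-3-(3-{[4-(benzyloxy)-3-methoxyphenyl]methoxy}propanoyl)oxazolidin-2-one, via pivalic mixed anhydride 6 (not isolated)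
Conditions: PivCl, Et3N, THF, −20 °C; then 5, LiCl, rt
Reagents that add atoms: none
Why: N-Acylation of the oxazolidinone through the pivalic mixed anhydride with LiCl/Et3N activation is the standard one-pot entry to auxiliary imides; the only stereocentre is the one brought by 5.

Step 4
Reactants: 7 (S)-4-benzyl-3-(3-{[4-(benzyloxy)-3-methoxyphenyl]methoxy}propanoyl)oxazolidin-2-one; 8 4-(benzyloxy)-3-methoxybenzaldehyde
Product: 10 (S)-4-benzyl-3-[(2S,3S)-3-[4-(benzyloxy)-3-methoxyphenyl]-2-({[4-(benzyloxy)-3-methoxyphenyl]methoxy}methyl)-3-hydroxypropanoyl]oxazolidin-2-one, via Z-dibutylboron enolate 9 (not isolated)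
Conditions: Bu2BOTf, i-Pr2NEt, CH2Cl2, −78 → 0 °C; 8, −78 → 0 °C; pH 7 buffer, MeOH, H2O2, 0 °C
Reagents that add atoms: none
Why: Evans syn-aldol reaction: the Z-boron enolate reacts through a closed chair transition state with the auxiliary shielding one enolate face, which sets the aryl carbinol centre (3S) and the α-centre (2S); only the carbinol centre has to last, because the α-centre is re-set in step 7.

Step 5
Reactants: 10 the syn-aldol imide
Product: 11 (2S,3S)-3-[4-(benzyloxy)-3-methoxyphenyl]-2-({[4-(benzyloxy)-3-methoxyphenyl]methoxy}methyl)-3-hydroxy-N-methoxy-N-methylpropanamide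
Conditions: MeNH(OMe)·HCl, AlMe3, CH2Cl2, −20 → 0 °C; Rochelle salt work-up
Reagents that add atoms: N,O-dimethylhydroxylamine hydrochloride, CNOC.Cl
Why: Aluminium amide transamination of a β-hydroxy imide (Weinreb amide formation) proceeds through the aluminium alkoxide without retro-aldol cleavage or epimerisation and releases the auxiliary.

Step 6
Reactants: 11 the Weinreb amide
Product: 12 (3S,4S)-4-[4-(benzyloxy)-3-methoxyphenyl]-3-({[4-(benzyloxy)-3-methoxyphenyl]methoxy}methyl)-1-chloro-4-hydroxybutan-2-one
Conditions: MeLi·LiBr (1.0 equiv), THF, −78 °C; then ICH2Cl (3 equiv), MeLi·LiBr (2.5 equiv), −78 °C; sat. NH4Cl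
Reagents that add atoms: chloroiodomethane, ClCI
Why: Chloromethyllithium from I/Li exchange adds to the Weinreb amide and the chelated tetrahedral intermediate prevents over-addition (Weinreb ketone synthesis, chloromethyl homologation); the stereocentres are untouched at −78 °C.

Step 7
Reactants: 12 the chloromethyl ketone
Product: 14 (4R,5S)-5-[4-(benzyloxy)-3-methoxyphenyl]-4-({[4-(benzyloxy)-3-methoxyphenyl]methoxy}methyl)oxolan-3-one (trans), via cis-oxolanone 13 (not isolated)
Conditions: K2CO3, NaI (cat.), MeCN, rt; then DBU (cat.), rt; chromatography to remove residual cis isomer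
Reagents that add atoms: none
Why: Intramolecular Williamson etherification (5-exo-tet at the SN2-active α-chloroketone carbon) closes the oxolan-3-one as the cis isomer, and base-mediated enolisation then equilibrates the α-centre to the favoured trans isomer, so C4 is dictated by the untouched aryl-bearing C5; loss of the ring oxygen would be the reverse of a 5-endo-trig closure and is not expected.

Step 8
Reactants: 14 the trans-oxolan-3-one
Product: 15 (1S,2R,5R,6S)-2,6-bis[4-(benzyloxy)-3-methoxyphenyl]-3,7-dioxabicyclo[3.3.0]octan-1-ol (cis-fused, both aryl groups exo)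
Conditions: hν (medium-pressure Hg lamp, Pyrex filter, λ > 300 nm), degassed benzene (0.01 M), rt
Reagents that add atoms: none
Why: Excitation of the n→π* band of the ring ketone gives a carbonyl-centred excited state whose oxygen abstracts one of the benzylic, α-oxygenated hydrogens of the side-chain OCH2Ar group through a seven-membered transition state (1,6-hydrogen transfer; there is no carbon-bound γ-hydrogen, the γ-positions being O and an arene carbon), and the resulting 1,5-biradical (tertiary ketyl at the carbonyl carbon, α-alkoxybenzyl radical) collapses by radical–radical coupling to the new C–C bond. The closest known reaction type is the Norrish–Yang photocyclisation with δ-hydrogen abstraction, which is established for β-(alkoxymethyl) ketones and for 4-[(arylmethoxy)methyl]oxolan-3-ones giving 3,7-dioxabicyclo[3.3.0]octan-1-ols. The new oxolane ring closes by joining the two ends of a five-atom chain (biradical collapse to a five-membered ring, no Baldwin restriction) and can only be cis-fused to the existing oxolanone ring. The carbinol centre C1 is therefore controlled by C5–H, because the side chain reaches the carbonyl carbon only from its own face, and at C2 the aryl group is expected exo, on the convex face and cis to the new OH, because the endo transition state pushes it into the concave face of the forming bicycle. The step needs δ-abstraction to outrun α-cleavage (Norrish type I) and abstraction from the phenolic O-benzyl groups; the first is favoured by the weak, doubly activated C–H bond held next to the carbonyl oxygen, the second is excluded by distance.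

Step 9
Reactants: 15 the dioxabicyclooctanol
Product: 16 (2R,3S,4S)-2-[4-(benzyloxy)-3-methoxyphenyl]-4-{[4-(benzyloxy)-3-methoxyphenyl]methyl}-3-(hydroxymethyl)oxolan-3-ol
Conditions: Et3SiH (3 equiv), BF3·OEt2 (2 equiv), CH2Cl2, −78 → −30 °C; aq. NaHCO3
Reagents that add atoms: none
Why: Ionic hydrogenation of a benzylic ether: BF3 ionises the C6–O7 bond to a 4-alkoxybenzyl cation that the silane reduces, whereas ionisation at C2 is retarded because that cation would sit next to the oxygen-bearing quaternary C1 (β-oxygen effect); no stereocentre of the product is touched and the relay centre C6 becomes CH2.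

Step 10
Reactants: 16 the di-O-benzyl ether of the target
Product: 17 (2R,3S,4S)-2-(4-hydroxy-3-methoxyphenyl)-4-[(4-hydroxy-3-methoxyphenyl)methyl]-3-(hydroxymethyl)oxolan-3-ol (target)
Conditions: H2 (1 atm), 10% Pd/C, EtOAc/MeOH, rt, stopped after uptake of 2 equiv
Reagents that add atoms: none
Why: Hydrogenolysis of the two aryl benzyl ethers over Pd/C is much faster than cleavage of the remaining dialkyl benzylic C2–O bond, which is further deactivated by the adjacent carbinol, so the three stereocentres are preserved.

**Compound list**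

1 | 4-(benzyloxy)-3-methoxybenzyl alcohol | OCc1ccc(OCc2ccccc2)c(OC)c1 | starting material
2 | methyl acrylate | C=CC(=O)OC | starting material
3 | methyl 3-{[4-(benzyloxy)-3-methoxyphenyl]methoxy}propanoate | COC(=O)CCOCc1ccc(OCc2ccccc2)c(OC)c1 | intermediate
4 | 3-{[4-(benzyloxy)-3-methoxyphenyl]methoxy}propanoic acid | OC(=O)CCOCc1ccc(OCc2ccccc2)c(OC)c1 | intermediate
5 | (S)-4-benzyloxazolidin-2-one | O=C1N[C@@H](Cc2ccccc2)CO1 | starting material
6 | pivalic mixed anhydride of 4 | CC(C)(C)C(=O)OC(=O)CCOCc1ccc(OCc2ccccc2)c(OC)c1 | intermediate (not isolated)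
7 | (S)-4-benzyl-3-(3-{[4-(benzyloxy)-3-methoxyphenyl]methoxy}propanoyl)oxazolidin-2-one | O=C(CCOCc1ccc(OCc2ccccc2)c(OC)c1)N1[C@@H](Cc2ccccc2)COC1=O | intermediate
8 | 4-(benzyloxy)-3-methoxybenzaldehyde | O=Cc1ccc(OCc2ccccc2)c(OC)c1 | starting material
9 | Z-dibutylboron enolate of 7 | CCCCB(CCCC)O/C(=C\COCc1ccc(OCc2ccccc2)c(OC)c1)N1[C@@H](Cc2ccccc2)COC1=O | intermediate (not isolated)
10 | (S)-4-benzyl-3-[(2S,3S)-3-[4-(benzyloxy)-3-methoxyphenyl]-2-({[4-(benzyloxy)-3-methoxyphenyl]methoxy}methyl)-3-hydroxypropanoyl]oxazolidin-2-one | O=C([C@@H](COCc1ccc(OCc2ccccc2)c(OC)c1)[C@H](O)c1ccc(OCc2ccccc2)c(OC)c1)N1[C@@H](Cc2ccccc2)COC1=O | intermediate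
11 | (2S,3S)-3-[4-(benzyloxy)-3-methoxyphenyl]-2-({[4-(benzyloxy)-3-methoxyphenyl]methoxy}methyl)-3-hydroxy-N-methoxy-N-methylpropanamide | CON(C)C(=O)[C@@H](COCc1ccc(OCc2ccccc2)c(OC)c1)[C@H](O)c1ccc(OCc2ccccc2)c(OC)c1 | intermediate
12 | (3S,4S)-4-[4-(benzyloxy)-3-methoxyphenyl]-3-({[4-(benzyloxy)-3-methoxyphenyl]methoxy}methyl)-1-chloro-4-hydroxybutan-2-one | ClCC(=O)[C@@H](COCc1ccc(OCc2ccccc2)c(OC)c1)[C@H](O)c1ccc(OCc2ccccc2)c(OC)c1 | intermediate
13 | (4S,5S)-5-[4-(benzyloxy)-3-methoxyphenyl]-4-({[4-(benzyloxy)-3-methoxyphenyl]methoxy}methyl)oxolan-3-one (cis) | COc1cc([C@@H]2[C@H](COCc3ccc(OCc4ccccc4)c(OC)c3)C(=O)CO2)ccc1OCc1ccccc1 | intermediate (not isolated)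
14 | (4R,5S)-5-[4-(benzyloxy)-3-methoxyphenyl]-4-({[4-(benzyloxy)-3-methoxyphenyl]methoxy}methyl)oxolan-3-one (trans) | COc1cc([C@@H]2[C@@H](COCc3ccc(OCc4ccccc4)c(OC)c3)C(=O)CO2)ccc1OCc1ccccc1 | intermediate
15 | (1S,2R,5R,6S)-2,6-bis[4-(benzyloxy)-3-methoxyphenyl]-3,7-dioxabicyclo[3.3.0]octan-1-ol | COc1cc([C@@H]2[C@H]3CO[C@H](c4ccc(OCc5ccccc5)c(OC)c4)[C@@]3(O)CO2)ccc1OCc1ccccc1 | intermediate
16 | (2R,3S,4S)-2-[4-(benzyloxy)-3-methoxyphenyl]-4-{[4-(benzyloxy)-3-methoxyphenyl]methyl}-3-(hydroxymethyl)oxolan-3-ol | COc1cc(C[C@H]2CO[C@H](c3ccc(OCc4ccccc4)c(OC)c3)[C@@]2(O)CO)ccc1OCc1ccccc1 | intermediate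
17 | (2R,3S,4S)-2-(4-hydroxy-3-methoxyphenyl)-4-[(4-hydroxy-3-methoxyphenyl)methyl]-3-(hydroxymethyl)oxolan-3-ol | COc1cc(C[C@H]2CO[C@H](c3ccc(O)c(OC)c3)[C@@]2(O)CO)ccc1O | target

**Count and risks**

Total steps: 10. Longest linear sequence: 10 steps (from 1).

Steps most likely to fail:

1. Step 8. The excited ketone may be quenched by charge transfer from the two electron-rich arenes, α-cleavage with loss of CO may compete with hydrogen transfer, or the exo/endo control at the aryl-bearing centre may be poor. The fallback avoids photochemistry, sets out from 14 and comes back at 15; it makes the C–C bond as a C=C bond and closes the ring through oxygen. Wittig olefination of 14 with the ylide from [4-(benzyloxy)-3-methoxybenzyl]triphenylphosphonium chloride (NaHMDS, THF) should give the benzylidene-oxolane F1. Epoxidation (mCPBA, NaHCO3, CH2Cl2, 0 °C) on the face anti to the neighbouring CH2OR branch should give the spiro-epoxide F2, whose tertiary C–O bond already has the configuration of 15. Acid (CSA cat., CH2Cl2, −20 °C, 1,3,5-trimethoxybenzene as cation trap) should then open the benzylic epoxide carbon with the side-chain ether oxygen in a five-membered closure. The 4-(benzyloxy)-3-methoxybenzyl group should leave from the oxonium ion, and the SN1-like substitution should place the aryl group exo, giving 15.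

2. Step 9. Ionisation may occur at the wrong benzylic C–O bond (C2–O3), or the benzylic cation may react further (Friedel–Crafts attack on the neighbouring arene, epimerisation at C2). The fallback sets out from 15 and arrives directly at 17, leaving the cationic manifold. Neutral catalytic hydrogenolysis (H2, Pd/C or Pd(OH)2/C, EtOAc/MeOH, rt) should first remove the two O-benzyl groups. It should then cleave the C6–O7 bond on the catalyst surface, because this is the accessible benzylic ether (next to a methine, not to the quaternary carbinol). This also takes over step 10.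

3. Step 6. The lithium aldolate of 11 may undergo retro-aldol cleavage or β-elimination of the arylmethoxide, and chloromethyllithium may decompose before it adds. The fallback sets out from 10 and comes back at 13, which is equilibrated to 14 as in step 7; it replaces the Weinreb/carbenoid sequence by acyl transfer to a sulfur ylide and a metal-carbene O–H insertion. Dimethylsulfoxonium methylide (Me3S(O)I, t-BuOK, THF, 0 °C → rt) should displace the auxiliary from 10 to give the β-keto sulfoxonium ylide F3. [Ir(cod)Cl]2 (cat., 1,2-dichloroethane, 70 °C) should then effect intramolecular O–H insertion of the carbinol to close the oxolan-3-one 13.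

**Further compounds**

F1 | step 8 | (2S,3R)-2-[4-(benzyloxy)-3-methoxyphenyl]-3-({[4-(benzyloxy)-3-methoxyphenyl]methoxy}methyl)-4-{[4-(benzyloxy)-3-methoxyphenyl]methylidene}oxolane (E/Z mixture) | COc1cc([C@@H]2[C@@H](COCc3ccc(OCc4ccccc4)c(OC)c3)C(=Cc5ccc(OCc6ccccc6)c(OC)c5)CO2)ccc1OCc1ccccc1
F2 | step 8 | (3S,6S,7R)-2,6-bis[4-(benzyloxy)-3-methoxyphenyl]-7-({[4-(benzyloxy)-3-methoxyphenyl]methoxy}methyl)-1,5-dioxaspiro[2.4]heptane (mixture at C2) | COc1cc([C@@H]2[C@@H](COCc3ccc(OCc4ccccc4)c(OC)c3)[C@]3(OC3c5ccc(OCc6ccccc6)c(OC)c5)CO2)ccc1OCc1ccccc1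
F0 | step 9 | none | none
F3 | step 6 | (3S,4S)-4-[4-(benzyloxy)-3-methoxyphenyl]-3-({[4-(benzyloxy)-3-methoxyphenyl]methoxy}methyl)-1-(dimethyloxo-λ6-sulfanylidene)-4-hydroxybutan-2-one | CS(C)(=O)=CC(=O)[C@@H](COCc1ccc(OCc2ccccc2)c(OC)c1)[C@H](O)c1ccc(OCc2ccccc2)c(OC)c1
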